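Readings and results stem from a simulated flask for substances that don't exist.

Rank the numbers of this flask by what an error in each does to the final D, and only then read off the one that counts. E turns L into D while L is fed in, but in Wednesday's run part of the L that has reacted does not show up as D.

- Wednesday's: L 0.027 M (fed, over 50 min); E 4.9 µM; the very flask that is asked about, followed so far; the fed solution adds 1.0 times the starting volume
- flask: L 0.027 M (fed, over 50 min); E 4.9 µM; time 15 h; the fed solution adds 1.0 times the starting volume

- Wednesday's (time / h: L / %, D / %): 0.167: 7.6, 10.6; 0.500: 9.4, 42.4; 0.833: 11.9, 73.1; 1.33: 0.4, 83.0; 2.00: 0.7, 83.7; 2.50: 0, 83.8; 3.00: 0, 84.5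

(standard deviation of a reading: 0.5 percentage points)

- charges are per starting volume, the dose included; the dosed solution carries all of it
- the numbers in the tables scatter with a standard deviation of 0.5 percentage points
- the reaction counts as stopped when no species that holds the L changes by six tenths of a point or more over the second half of the time
- percentages count the whole charge, also what has not yet gone in

- at 15 h, what has stopped the reaction, if anything has (all of L has reacted / it is still moving)
- how much of the L has reacted by 15 h
- how much D there is at 15 h, in percent of the L charged

The time asked counts little: in Wednesday's run L reads 0 % at 3.00 h, and D moves by 1.5 percentage points after 1.33 h. [L], [E] and the dosing time count here through the readings, since this is the same flask followed further. What remains is how the reacting L divides. Divide the rate at which L goes missing by the rate at which D forms, and time drops out.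

At 0.833 h the feed is over, L reads 11.9 % and D 73.1 %, so missing L over D is 0.205; call this the loss ratio, a selectivity factor turned upside down. If the remaining L divides the same way, I reckon D ends at 83.0 %. Either reading, off by 0.5 points, moves that by about as much.

The forecast says all of L has reacted, with 100 % reacted and D at 84.5 %, between 83.3 % and 89 %, which is above my figure. Its grounds: “this looks like a parallel side branch rather than an intermediate on the way to D”.

At 15 h in the flask all of L has reacted, 100 % of it, and D stands at 83.5 %. With E at 4.02 µM and the rest held, the answer for D moves by 5 points.

    2 L → Q (k = 0.160 M⁻¹ s⁻¹)
    L + E → D + E, rate k2*[L]*[E]/(1 + ([L]/Km2) + ([L]/Ksi2)^2) (24.0 mM, 16.0 mM, k = 880 M⁻¹ s⁻¹)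

While the denominator stays near one, these rate laws make the loss ratio go as [L]/[E]; if the feed holds [L] roughly inverse to [E], it can be carried as the inverse square of [E]. At 12.0 µM of E, all else held, I reckon it at 0.0342, which puts D at 96.7 %. That neighbour flask gives 96.3 % of D at 15 h.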